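All constants are invented; the flask was simulated.

Per second is the unit in which this flask is read, each loss of Z being written below as a first-order constant.

    Q ⇌ L, rate k1*(cs1 - [L]) while solid is left; crystals form when [L] > cs1 (cs1 = 0.45 M, k1 = 0.24 s⁻¹)
    L + Z → L.Z (k2 = 0.11 M⁻¹ s⁻¹)
    Z → J (k3 = 0.0086 s⁻¹)
    X ⇌ L.Z, rate k4*(cs4 - [L.Z]) while solid is left; crystals form when [L.Z] > cs4 (cs4 = 0.40 M, k4 = 9.6 s⁻¹)
    G ⇌ Z, rate k5*(cs5 - [Z]) while solid is left; crystals form when [Z] > cs5 (cs5 = 0.55 M, k5 = 2.4 s⁻¹)
    Z ⇌ E (K6 = 0.58, k6 = 0.090 s⁻¹)

Q 1.1 M; G 0.770 M; time 40 s

1. the L.Z and X together standing at 40 s, as a percentage of the Q charged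
2. the change that raises the amount of L.Z and X together at 40 s, in percent of the Q charged most ("none" if none brings more than 2 percentage points) (north / west / south-west / south / none)
3. amount of L.Z and X together at 40 s, in percent of the Q charged, after south-west

- north: doubling the solubility in step 5, all else as stated
- west: doubling the solubility in step 1, all else as stated
- south-west: doubling the dissolution coefficient of step 4, all else as stated
- south: doubling the dissolution coefficient of step 5, all else as stated

- amounts and yields of L.Z count X too
- given per volume of solution although it is solid: Q, X, G
- at the start none of Q is in solution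
- at the start none of G is in solution
- run time (flask): 40 s

Two numbers seem to clash. Z has a half-life of 81 s towards J by that step alone, twice the run, so J looks negligible. Yet L.Z is not expected to reach the 70.0% that the charges allow.

The clearing comes from comparing rates at one moment. With c(L) at its solubility of 0.45 M, Z goes to L.Z with a pseudo-first-order constant of 0.0495 s⁻¹, against 0.0086 s⁻¹ towards J. The Z share, the fraction of spent Z that ends as L.Z, is the first constant over the sum of both: 85.2%. At fixed c(L) time does not enter this share, so the slow step takes its part of Z throughout, and the ceiling, in percent of the Q charged, falls to 59.6%. The comparison drifts, since c(L) starts at zero and the share starts lower.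

E relaxes with Z in 2.83 s, faster than the run, so free Z is taken as a fixed part of the Z and E pool. That pool then decays at 0.0368 s⁻¹. My reckoning spends 77.0% of the pool by the asked time, giving 45.9%, an estimate that takes c(L) at its solubility from the start. The change west, doubling the solubility of L, gives a share of 92.0%, a pool constant of 0.0681 s⁻¹ and 60.2%, a gain of 14 percentage points. That gain holds c(L) at 0.900 M, but this c(L) and that product together come to 1.56 M, more than the 1.1 M of Q charged, so the gain is a rough estimate. South-west doubles the dissolution coefficient of step 4, which joins X and L.Z; these two are counted together and the coefficient stands nowhere in the Z share, so the reckoning stays as it is after south-west.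

The forecast, lower than this reckoning, gives 42.5%, names west because that change “makes L.Z win the competition for Z clearly”, and gives 42.5% after south-west. The flask gives 39.3%, with west best at a gain of 12 points, and 39.3% after south-west.

At 40.0 s the flask holds 0.433 M of L.Z and X against 0.101 M of J, a read share of 81.1%, lower than the Z share. The neighbouring flask is charged with 2.8 M of Q and the same G. The Z share contains no Q charge, so the same molar product is reckoned there, which is 15.5% of its Q. That neighbouring flask holds 0.101 M of J and 0.137 M of Z, and its L.Z and X stand at 15.5%.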